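(The earlier runs and the new flask come from a simulation with constants of no real substance; scatter was added.)

Start from the late readings. At 80.0 min in Wednesday's run, left-handed substrate plus left-handed product stand at 61.0 % of the charge, 11.0 % above the 0.5 charged as that hand, so about that much, as a reading, has crossed over from the right-handed substrate.

the same everywhere: left-handed substrate 16 mM; right-handed substrate 16 mM; impurity 4.1 µM
- Wednesday's: coupling partner 40 mM; racemization catalyst 21 µM; run made earlier
- Sunday's: coupling partner 40 mM; racemization catalyst 48 µM; run made earlier
- flask: coupling partner 40.0 mM; racemization catalyst 32 µM; time 2.0 h

- Wednesday's (time / min: left-handed product / %, right-handed product / %, left-handed substrate / %): 15.0: 28, 15, 26; 30.0: 41, 26, 18; 40.0: 44, 24, 15; 60.0: 53, 29, 10; 80.0: 53, 30, 8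
- Sunday's (time / min: left-handed product / %, right-handed product / %, left-handed substrate / %): 15.0: 29, 15, 25; 30.0: 42, 20, 16; 40.0: 48, 23, 16; 60.0: 54, 30, 8; 80.0: 57, 31, 4

(scatter of a reading: 1.5 percentage points)

- left-handed product and right-handed product together, in percent of the left-handed substrate and right-handed substrate charged together, at 2.0 h
- excess of left-handed product over right-handed product in the product at 2.0 h
- whether the exchange between left-handed substrate and right-handed substrate keeps pace with the reaction: how far the product's excess at 2.0 h gets from its value without exchange to its value with instant exchange (above 80 % keeps pace, below 20 % hardly takes part, else lags behind)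

- coupling partner is single-handed; left-handed substrate and right-handed substrate are mirror images of each other, charged as a racemate, each of them at the stated concentration
- an excess is the difference of the two amounts in percent of their sum
- an excess is below zero if the other one leads
- the handed part of coupling partner does not stay in what it makes, so the products of the two hands are mirror images too

Now ask how much crossing the coupling needs. Pool the first readings of both runs, when the substrates stand near each other (in Wednesday's run 26 % left-handed against 31.0 % right-handed by balance), to get the product excess, a reading of the selectivity factor:

ceiling excess = (left-handed − right-handed product) / (their sum), at 15.0 min = 31.0 %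

Doubt it: a scatter of 1.5 percentage points per reading moves this by some points. Accept it as a reading. Holding that excess takes a crossing of 0.5 × product fraction × ceiling excess:

Wednesday's run, 80.0 min: found 11.0 %, needed 12.9 %, quotient 0.854

Sunday's run, 80.0 min: found 11.0 %, needed 13.7 %, quotient 0.806

Call this quotient the crossing ratio, the part of the needed crossing that was done. It reads 0 with no exchange and 1 with instant exchange.

Object that Sunday's catalyst is twice Wednesday's, yet its ratio is no higher. Each found crossing rests on two readings with a scatter of 1.5 points each, and the two ratios differ by 0.0480, so read no catalyst effect from that gap. Object too that this ratio is not the asked share. The pooled excess at 80.0 min, 28.7 %, lies close under the ceiling, so expect about that excess, with exchange keeping pace. One doubt stays open: the last reading of either run stands at 80.0 min, and the flask runs longer, to 2.0 h.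

The forecast gives 92 %, 29.5 % and "keeps pace": “Product excess stays flat near 30% throughout, and more than doubling the catalyst changes little”.

The flask gives 92.6 %, 28.7 % and "keeps pace", 87 % of the way.

    coupling partner + left-handed substrate → left-handed product (k = 0.0290 /M/s)
    coupling partner + right-handed substrate → right-handed product (k = 0.0150 /M/s)
    left-handed substrate + racemization catalyst ⇌ right-handed substrate + racemization catalyst, rate k3*[racemization catalyst]*[left-handed substrate] forward; the back reaction follows from the equilibrium constant (k = 130 /M/s)
    racemization catalyst + impurity → spent catalyst A (k = 5800 /M/s)
    coupling partner + racemization catalyst → spent catalyst B (k = 0.0150 /M/s)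

The crossing ratio of the flask at 2.00 h is 0.909; in the neighbour charged with 10 mM of coupling partner it is 1.01, with excess 31.4 %. In the flask, coupling uses left-handed substrate at 0.31 of the forward exchange rate (forward step alone) at 0.252 h and at 0.50 of it at 2.00 h, still slower. By that time racemization catalyst stands at 14.5 % of its charge and coupling partner at 25.9 % of its own.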